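**Plan**
- Rings: A = spiro δ-lactone, B = cyclohexane with the tertiary alcohol, C = cyclopentane, D/E = bicyclo[2.2.2]octenone, F = γ-lactone.
- Enabling feature: the ring B bond between the spiro carbon (shared by rings A and B) and the carbinol carbon C(CH3)(OH) is the aldol bond of the unit O=C–CH=CH–C(spiro)–C(OH), a δ-hydroxy-α,β-unsaturated lactone. The spiro carbon is thus the γ-carbon of a ring A dienolate and the carbinol carbon a methyl ketone.
- Cuts, in order: (i) that ring B bond; (ii) the CH2–C(sp2) bond joining the ethano chain to ring A; (iii) acetyl back to ethylidene; (iv) the two Diels–Alder bonds of rings D/E (which also close ring C) and the Claisen bond to the dienone quaternary carbon; (v) the aryl ether C–O bond.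
- Forward: ring F is present from the phthalide; rings C, D and E arise together in one Claisen/Diels–Alder cascade; ring A is attached preformed; ring B closes last.
- Stereochemistry: one carbinol centre from an asymmetric transfer hydrogenation, inverted by Mitsunobu and relayed by the chair Claisen to the dienone quaternary carbon, which fixes the other three cage centres in the cycloaddition. The ring C methine comes from face-selective epoxidation plus a stereospecific hydride shift; the spiro and carbinol centres are set by the cage in the final aldol.

Key step: step 13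

Assumption: compounds 1, 6 and 16 are taken as commercial, and the (R,R)-diamine catalyst of step 4 is assumed to give the (R)-alcohol as it does with other alkynyl methyl ketones.

Step 1
Reactants: 1 4-methoxy-3,5-dimethylbenzoic acid
Product: 4 5-methoxy-4,6-dimethylisobenzofuran-1(3H)-one, via dilithiated benzoate 2 (not isolated), via hydroxymethyl acid 3 (not isolated)
Conditions: s-BuLi (2.2 equiv), TMEDA, THF, −90 °C; HCHO (gas), −78 to 0 °C; 2 M HCl, 25 °C
Reagents that add atoms: formaldehyde C=O
Why: Carboxylate-directed ortho-lithiation (directed ortho-metalation; the two ortho positions are equivalent) and addition to formaldehyde give a 2-(hydroxymethyl)benzoic acid that should lactonize on acidification to the phthalide (ring F).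

Step 2
Reactants: 4 5-methoxy-4,6-dimethylisobenzofuran-1(3H)-one
Product: 5 5-hydroxy-4,6-dimethylisobenzofuran-1(3H)-one
Conditions: BBr3, CH2Cl2, −78 to 0 °C; H2O
Reagents that add atoms: none
Why: Lewis-acid cleavage of the aryl methyl ether (BBr3 demethylation) should be faster than attack on the phthalide at low temperature and frees the phenol.

Step 3
Reactants: 6 4-bromobut-1-yne
Product: 8 6-bromohex-3-yn-2-one, via lithium acetylide 7 (not isolated)
Conditions: n-BuLi, THF, −78 °C; N-methoxy-N-methylacetamide, −78 to −20 °C; cold 1 M HCl
Reagents that add atoms: N-methoxy-N-methylacetamide CC(=O)N(C)OC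
Why: Acylation of a lithium acetylide with a Weinreb amide stops at the ketone because the chelated adduct survives until the acidic quench, and deprotonation of the alkyne should outrun attack on the primary bromide at −78 °C.

Step 4
Reactants: 8 6-bromohex-3-yn-2-one
Product: 9 (2R)-6-bromohex-3-yn-2-ol
Conditions: RuCl[(R,R)-TsDPEN](p-cymene) (1 mol%), KOH (1 mol%), i-PrOH, 25 °C
Reagents that add atoms: none
Why: Noyori asymmetric transfer hydrogenation of an alkynyl methyl ketone should give the (R)-propargylic alcohol, the only stereocentre brought in by a chiral reagent.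

Step 5
Reactants: 5 5-hydroxy-4,6-dimethylisobenzofuran-1(3H)-one; 9 (2R)-6-bromohex-3-yn-2-ol
Product: 10 5-{[(2S)-6-bromohex-3-yn-2-yl]oxy}-4,6-dimethylisobenzofuran-1(3H)-one
Conditions: PPh3, DIAD, toluene, 0 to 25 °C
Reagents that add atoms: none
Why: Mitsunobu reaction: the acidic para-acyl phenol displaces the activated propargylic alcohol by SN2 with inversion, which should give the (S)-ether.

Step 6
Reactants: 10 5-{[(2S)-6-bromohex-3-yn-2-yl]oxy}-4,6-dimethylisobenzofuran-1(3H)-one
Product: 11 5-{[(2S)-6-bromo-3,4-dimethylidenehexan-2-yl]oxy}-4,6-dimethylisobenzofuran-1(3H)-one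
Conditions: second-generation Grubbs catalyst RuCl2(=CHPh)(PCy3)(H2IMes) (10 mol%), ethylene (1 atm), toluene, 80 °C
Reagents that add atoms: ethylene C=C
Why: Ene–yne cross-metathesis with ethylene converts the internal alkyne into a 2,3-disubstituted buta-1,3-diene and leaves the ether stereocentre and the bromide untouched.

Step 7
Reactants: 11 5-{[(2S)-6-bromo-3,4-dimethylidenehexan-2-yl]oxy}-4,6-dimethylisobenzofuran-1(3H)-one
Product: 13 bromoethyl (Z)-ethylidene cage keto lactone (rings C/D/E/F), via ortho-dienone 12 (not isolated)
Conditions: 1,2-dichlorobenzene (0.01 M), BHT, 180 °C, sealed tube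
Reagents that add atoms: none
Why: Aromatic Claisen rearrangement to the methyl-blocked ortho carbon next to the lactone CH2, then intramolecular Diels–Alder reaction of the ortho-dienone with the terminal C=CH2 of the side-chain diene: the chair transition state with equatorial methyl should carry the (S)-ether centre over to the (R)-quaternary dienone carbon and the (Z)-ethylidene, the three-atom tether lets the alkene add only to the diene face it hangs from so that the other three cage stereocentres follow, and because the rearrangement is reversible the dienone that keeps the lactone C=C inside the five-membered ring is the one expected to be trapped.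

Step 8
Reactants: 13 bromoethyl (Z)-ethylidene cage keto lactone
Product: 14 spiro-epoxide of 13
Conditions: mCPBA, NaHCO3, CH2Cl2, 0 °C
Reagents that add atoms: mCPBA OOC(=O)c1cccc(Cl)c1
Why: Prilezhaev epoxidation is selective for the electron-rich trisubstituted ethylidene over the lactone-conjugated alkene, and the peracid should approach the ring C face anti to the bridge CH2 on the neighbouring quaternary carbon, the face the acetyl group must occupy.

Step 9
Reactants: 14 spiro-epoxide of 13
Product: 15 bromoethyl cage methyl ketone
Conditions: BF3·OEt2 (0.2 equiv), CH2Cl2, −78 to −40 °C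
Reagents that add atoms: none
Why: Meinwald rearrangement: the Lewis acid opens the epoxide at the tertiary ring carbon and hydride shifts from the adjacent CH anti to the leaving oxygen, so the acetyl group should keep the former oxygen face and the ring C methine hydrogen take the opposite face, as in the target.

Step 10
Reactants: 16 2,2-dimethylcyclopentane-1,3-dione
Product: 17 6,6-dimethyloxane-2,5-dione
Conditions: mCPBA, NaHCO3, CH2Cl2, 25 °C
Reagents that add atoms: mCPBA OOC(=O)c1cccc(Cl)c1
Why: Baeyer–Villiger oxidation with migration of the quaternary carbon inserts one oxygen to give the six-membered keto lactone, and the remaining α-acyloxy ketone is deactivated towards a second insertion.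

Step 11
Reactants: 17 6,6-dimethyloxane-2,5-dione
Product: 18 6,6-dimethyl-2-oxo-3,6-dihydro-2H-pyran-5-yl trifluoromethanesulfonate
Conditions: Tf2O, 2,6-di-tert-butyl-4-methylpyridine, CH2Cl2, 0 to 25 °C
Reagents that add atoms: triflic anhydride O=S(=O)(OS(=O)(=O)C(F)(F)F)C(F)(F)F
Why: Enol triflate formation under non-basic conditions; the ketone can enolize only towards its CH2 because the other side is the quaternary C(CH3)2 carbon, which places the C=C of the future ring A in the deconjugated position.

Step 12
Reactants: 15 bromoethyl cage methyl ketone; 18 6,6-dimethyl-2-oxo-3,6-dihydro-2H-pyran-5-yl trifluoromethanesulfonate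
Product: 20 seco-ring-B keto lactone (ring A as the β,γ-unsaturated lactone), via alkylzinc bromide 19 (not isolated)
Conditions: Zn dust, LiCl, THF, 45 °C; then 18, Pd(OAc)2 (5 mol%), SPhos (10 mol%), THF, 25 °C
Reagents that add atoms: none
Why: Negishi sp3–sp2 cross-coupling: zinc should insert into the primary bromide without touching ketones or lactones, and palladium couples the alkylzinc with the enol triflate, joining ring A (still without a stereocentre) to the cage.

Step 13
Reactants: 20 seco-ring-B keto lactone
Product: 23 andibenin B, via lithium dienolate 21 (not isolated), via chlorozinc dienolate 22 (not isolated)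
Conditions: LiN(SiMe3)2 (1.05 equiv), THF, −78 °C; ZnCl2 (1.2 equiv), −78 to −30 °C; AcOH, −78 °C
Reagents that add atoms: none
Why: LiN(SiMe3)2 removes a proton from the lactone CH2 that is both allylic and α to the carbonyl (several pK units more acidic than the methyl ketone), ZnCl2 turns the lithium dienolate into the less basic zinc dienolate, and its γ-carbon adds to the ketone in an intramolecular vinylogous aldol addition of the Reformatsky type. Ring B closes by 6-(enolexo)-exo-trig attack of the γ-carbon on the carbonyl, whereas attack through the α-carbon would need an eight-membered ring, so the γ-regiochemistry is set by the tether. The carbinol centre should be controlled by the cage: ring C holds the forming ring B in the chair whose axial site at the carbonyl carbon is syn to the bond from the neighbouring quaternary carbon to the bridgehead, so the acetyl methyl stays equatorial and the oxygen becomes axial. The spiro centre should be controlled by a closed six-membered transition state in which zinc bridges the lactone α-carbon and the ketone oxygen, which puts the ring A CH= carbon cis to that oxygen on ring B and the C(CH3)2–O carbon trans to it, as in the target. The step needs chemoselective enolization and site selectivity among four carbonyl groups: the bridging ketone has no α-hydrogen and lies a seven-membered ring away, the γ-lactone has no γ-hydrogen, and the ketone methyl is the weaker acid. The cold acetic acid quench is meant to stop retro-aldol cleavage, translactonization by the new alkoxide and ring opening of the pyran dienolate.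

**Compound list**
1 | 4-methoxy-3,5-dimethylbenzoic acid | COc1c(C)cc(cc1C)C(=O)O | starting material
2 | lithium 2-lithio-4-methoxy-3,5-dimethylbenzoate | [Li]c1c(C)c(OC)c(C)cc1C(=O)O[Li] | intermediate (not isolated)
3 | 2-(hydroxymethyl)-4-methoxy-3,5-dimethylbenzoic acid | COc1c(C)cc(C(=O)O)c(CO)c1C | intermediate (not isolated)
4 | 5-methoxy-4,6-dimethylisobenzofuran-1(3H)-one | COc1c(C)cc2C(=O)OCc2c1C | intermediate
5 | 5-hydroxy-4,6-dimethylisobenzofuran-1(3H)-one | Cc1cc2C(=O)OCc2c(C)c1O | intermediate
6 | 4-bromobut-1-yne | C#CCCBr | starting material
7 | (4-bromobut-1-yn-1-yl)lithium | [Li]C#CCCBr | intermediate (not isolated)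
8 | 6-bromohex-3-yn-2-one | CC(=O)C#CCCBr | intermediate
9 | (2R)-6-bromohex-3-yn-2-ol | C[C@@H](O)C#CCCBr | intermediate
10 | 5-{[(2S)-6-bromohex-3-yn-2-yl]oxy}-4,6-dimethylisobenzofuran-1(3H)-one | C[C@H](Oc1c(C)cc2C(=O)OCc2c1C)C#CCCBr | intermediate
11 | 5-{[(2S)-6-bromo-3,4-dimethylidenehexan-2-yl]oxy}-4,6-dimethylisobenzofuran-1(3H)-one | C[C@H](Oc1c(C)cc2C(=O)OCc2c1C)C(=C)C(=C)CCBr | intermediate
12 | (4R)-4-[(2Z)-5-bromo-2-ethylidene-3-methylidenepentyl]-4,6-dimethyl-3,4-dihydroisobenzofuran-1,5-dione (ortho-dienone) | O=C1C(C)=CC2=C(COC2=O)[C@@]1(C)C/C(=C/C)C(=C)CCBr | intermediate (not isolated)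
13 | Diels–Alder adduct: bicyclo[2.2.2]octenone fused to the γ-lactone and to a cyclopentane carrying an exocyclic (Z)-ethylidene, with a 2-bromoethyl group on the quaternary carbon shared by rings C and D; cage configuration as in the target | BrCC[C@@]13C[C@@]4(C)C=C5C(=O)OC[C@]51[C@@](C)(C/C3=C/C)C4=O | intermediate
14 | spiro-epoxide of 13, oxygen on the ring C face anti to the bridge CH2 | BrCC[C@@]13C[C@@]4(C)C=C5C(=O)OC[C@]51[C@@](C)(C[C@@]32O[C@H]2C)C4=O | intermediate
15 | cage methyl ketone: acetyl on ring C cis to the 2-bromoethyl chain | BrCC[C@@]13C[C@@]4(C)C=C5C(=O)OC[C@]51[C@@](C)(C[C@H]3C(C)=O)C4=O | intermediate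
16 | 2,2-dimethylcyclopentane-1,3-dione | CC1(C)C(=O)CCC1=O | starting material
17 | 6,6-dimethyloxane-2,5-dione | CC1(C)OC(=O)CCC1=O | intermediate
18 | 6,6-dimethyl-2-oxo-3,6-dihydro-2H-pyran-5-yl trifluoromethanesulfonate | CC1(C)OC(=O)CC=C1OS(=O)(=O)C(F)(F)F | intermediate
19 | alkylzinc bromide derived from 15 | Br[Zn]CC[C@@]13C[C@@]4(C)C=C5C(=O)OC[C@]51[C@@](C)(C[C@H]3C(C)=O)C4=O | intermediate (not isolated)
20 | seco-ring-B keto lactone: cage methyl ketone linked by CH2CH2 to C5 of 6,6-dimethyl-3,6-dihydro-2H-pyran-2-one | CC1(C)OC(=O)CC=C1CC[C@@]13C[C@@]4(C)C=C5C(=O)OC[C@]51[C@@](C)(C[C@H]3C(C)=O)C4=O | intermediate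
21 | lithium dienolate of 20 (ring A as 6-oxido-2H-pyran) | CC1(C)OC(O[Li])=CC=C1CC[C@@]13C[C@@]4(C)C=C5C(=O)OC[C@]51[C@@](C)(C[C@H]3C(C)=O)C4=O | intermediate (not isolated)
22 | chlorozinc dienolate of 20 | CC1(C)OC(O[Zn]Cl)=CC=C1CC[C@@]13C[C@@]4(C)C=C5C(=O)OC[C@]51[C@@](C)(C[C@H]3C(C)=O)C4=O | intermediate (not isolated)
23 | andibenin B | CC1(C)OC(=O)C=C[C@]12CC[C@@]13C[C@@]4(C)C=C5C(=O)OC[C@]51[C@@](C)(C[C@H]3[C@@]2(C)O)C4=O | target

**Count**
Total steps: 13. Longest linear sequence: 9 steps (steps 3, 4, 5, 6, 7, 8, 9, 12, 13; the sequence through steps 1 and 2 is equally long).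

**Steps most likely to fail**

Step 13. The pyran dienolate may open by β-elimination of the ring oxygen to a dienoate before it adds. The aldolate may also revert or translactonize on warming, and the facial selectivity at the spiro carbon rests on the closed transition state.

Step 7. The allyl unit may migrate to the other ortho carbon (the one next to the aromatic CH), and that dienone may cyclize instead; thermal ionization of the allylic ether is a second loss. The fallback sets out from 4 and returns at 13, using a removable bromine on the only free ring position so that the competing diene terminus becomes fully substituted and loses its steric advantage. Bromination of 4 (Br2, AcOH) gives 7-bromo-5-methoxy-4,6-dimethylisobenzofuran-1(3H)-one F1, and BBr3 gives the bromophenol F2. Mitsunobu reaction with 9 gives the bromo aryl propargyl ether F3, and ethylene ene–yne metathesis gives the bromo aryl dienyl ether F4. Thermolysis as in step 7 passes through the bromo ortho-dienone F5 to the vinyl bromide cage F6, and zinc in acetic acid removes the vinylic bromine β to the lactone carbonyl to give 13.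

Step 9. A ring bond or the methyl group may migrate instead of hydride, or epoxidation from the other face may deliver the wrong configuration at the ring C methine. The fallback sets out from 13 and returns at 15 by hydroboration instead of epoxide rearrangement. 9-Borabicyclo[3.3.1]nonane (the bridging ketone, flanked by two quaternary carbons, should survive) followed by NaBO3 gives the secondary alcohol F7 by syn addition from the exposed face. Dess–Martin periodinane gives the epimeric methyl ketone F8. Equilibration with DBU through the enol is expected to move the acetyl group to the face anti to the bridge CH2 and so give 15, with the unwanted epimer recycled.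

**Further compounds**
F1 | step 7 | 7-bromo-5-methoxy-4,6-dimethylisobenzofuran-1(3H)-one | COc1c(C)c(Br)c2C(=O)OCc2c1C
F2 | step 7 | 7-bromo-5-hydroxy-4,6-dimethylisobenzofuran-1(3H)-one | Oc1c(C)c(Br)c2C(=O)OCc2c1C
F3 | step 7 | 7-bromo-5-{[(2S)-6-bromohex-3-yn-2-yl]oxy}-4,6-dimethylisobenzofuran-1(3H)-one | C[C@H](Oc1c(C)c(Br)c2C(=O)OCc2c1C)C#CCCBr
F4 | step 7 | 7-bromo-5-{[(2S)-6-bromo-3,4-dimethylidenehexan-2-yl]oxy}-4,6-dimethylisobenzofuran-1(3H)-one | C[C@H](Oc1c(C)c(Br)c2C(=O)OCc2c1C)C(=C)C(=C)CCBr
F5 | step 7 | bromo ortho-dienone (not isolated) | O=C1C(C)=C(Br)C2=C(COC2=O)[C@@]1(C)C/C(=C/C)C(=C)CCBr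
F6 | step 7 | vinyl bromide analogue of 13 | BrCC[C@@]13C[C@@]4(C)C(Br)=C5C(=O)OC[C@]51[C@@](C)(C/C3=C/C)C4=O
F7 | step 9 | secondary alcohol from hydroboration of 13 | BrCC[C@@]13C[C@@]4(C)C=C5C(=O)OC[C@]51[C@@](C)(C[C@@H]3[C@H](C)O)C4=O
F8 | step 9 | methyl ketone epimeric with 15 at the ring C methine | BrCC[C@@]13C[C@@]4(C)C=C5C(=O)OC[C@]51[C@@](C)(C[C@@H]3C(C)=O)C4=O
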